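**Assumption:** the target SMILES has no stereocentre and no E/Z-defined alkene (the prenyl alkene carries two identical methyls), so the molecule is achiral and "single enantiomer" needs no stereocontrol. The route has not been run; the key step is a proposal.

## Retrosynthetic overview

1. Target 18 ⇐ global desilylation of tetra-silyl flavone 17.
2. 17 ⇐ ynone 16 by a new Au(I)-catalysed 6-endo carboalkoxylation: the phenol's prenyloxymethyl acetal group shifts O→C3 while the pyranone closes, forming O1–C2 and C3–CH2 in one step.
3. 16 ⇐ propargylic alcohol 15 ⇐ A-ring aldehyde 9 + lithium acetylide from B-ring dibromo-olefin 14.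
4. 9 ⇐ 2,4,6-trihydroxybenzaldehyde (selective bis-TIPS, then ClCH2O-prenyl made from two prenol + CH2Br2, then AcCl); 14 ⇐ 3,4-dihydroxybenzaldehyde.
5. Ring order: A and B rings are purchased; the C ring (pyranone) is the only ring formed, in step 9.

## Route

**Step 1**
Reactants: 1 prenol (3-methylbut-2-en-1-ol), 2 equivalents; 2 dibromomethane, 1 equivalent
Product: 3 bis(prenyloxy)methane (diprenyl formal)
Conditions: prenol (2.1 equiv), NaH (2.2 equiv), THF, 0 °C; then CH2Br2 (1.0 equiv), Bu4NI (cat.), 60 °C
Reagents that add atoms: prenol (the second equivalent of 1), CC(C)=CCO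
Why: Double Williamson etherification in which two sodium prenoxides displace both bromides of CH2Br2; the intermediate bromomethyl prenyl ether is more reactive than CH2Br2, so the symmetrical formal forms cleanly.

**Step 2**
Reactants: 3 bis(prenyloxy)methane; 4 acetyl chloride
Product: 5 chloromethyl prenyl ether, used directly as a toluene solution (by-product prenyl acetate is inert and not carried forward)
Conditions: AcCl (1.0 equiv), ZnBr2 (0.1 mol%), toluene, 0 °C → rt
Reagents that add atoms: acetyl chloride, CC(=O)Cl
Why: Zn(II)-catalysed acetal/acyl chloride exchange gives the α-chloro ether under aprotic, HCl-free conditions that the acid-sensitive prenyl group tolerates.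

**Step 3**
Reactants: 6 2,4,6-trihydroxybenzaldehyde; 7 triisopropylsilyl chloride (2 equivalents)
Product: 8 2-hydroxy-4,6-bis(triisopropylsilyloxy)benzaldehyde
Conditions: TIPSCl (2.2 equiv), imidazole, DMF, 0 °C → rt
Reagents that add atoms: TIPSCl (the second equivalent of 7), CC(C)[Si](Cl)(C(C)C)C(C)C
Why: Selective phenol silylation; the 4-OH and one of the two equivalent ortho-OH groups react, while the remaining ortho-OH is deactivated by its hydrogen bond to the aldehyde and by the bulk of TIPS.

**Step 4**
Reactants: 8 2-hydroxy-4,6-bis(TIPSO)benzaldehyde; 5 chloromethyl prenyl ether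
Product: 9 2-{[(3-methylbut-2-en-1-yl)oxy]methoxy}-4,6-bis(triisopropylsilyloxy)benzaldehyde
Conditions: 5 (1.5 equiv, toluene solution), i-Pr2NEt (3 equiv), Bu4NI (10 mol%), CH2Cl2, 0 °C → rt
Reagents that add atoms: chloromethyl prenyl ether, CC(C)=CCOCCl
Why: O-alkylation of the phenol with a reactive α-chloro ether (MOM-type acetal formation) under amine base that leaves the aryl TIPS ethers and aldehyde untouched.

**Step 5**
Reactants: 10 3,4-dihydroxybenzaldehyde; 11 tert-butyldimethylsilyl chloride (2 equivalents)
Product: 12 3,4-bis(tert-butyldimethylsilyloxy)benzaldehyde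
Conditions: TBSCl (2.4 equiv), imidazole, DMF, rt
Reagents that add atoms: TBSCl (the second equivalent of 11), CC(C)(C)[Si](C)(C)Cl
Why: Standard exhaustive silylation of a catechol.

**Step 6**
Reactants: 12 3,4-bis(TBSO)benzaldehyde; 13 carbon tetrabromide
Product: 14 4-(2,2-dibromovinyl)-1,2-bis(tert-butyldimethylsilyloxy)benzene
Conditions: CBr4, PPh3, Et3N, CH2Cl2, 0 °C
Reagents that add atoms: carbon tetrabromide, BrC(Br)(Br)Br
Why: Corey–Fuchs dibromo-olefination (Wittig-type); Et3N buffers the phosphonium bromide so the aryl TBS ethers survive.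

**Step 7**
Reactants: 14 dibromo-olefin; 9 A-ring aldehyde
Product: 15 (±)-1-[2-{[(3-methylbut-2-en-1-yl)oxy]methoxy}-4,6-bis(TIPSO)phenyl]-3-[3,4-bis(TBSO)phenyl]prop-2-yn-1-ol (racemic; this carbinol centre is removed in step 8)
Conditions: 14 (1.3 equiv), n-BuLi (2.6 equiv), THF, −78 °C, 1 h; then 9, −78 → −40 °C; cold sat. NH4Cl quench
Reagents that add atoms: none
Why: Second stage of the Corey–Fuchs sequence gives the lithium acetylide in situ, which adds 1,2 to the aldehyde; low temperature and the bulky TIPS group suppress O→O silyl migration to the new alkoxide.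

**Step 8**
Reactants: 15 propargylic alcohol
Product: 16 1-[2-{[(3-methylbut-2-en-1-yl)oxy]methoxy}-4,6-bis(TIPSO)phenyl]-3-[3,4-bis(TBSO)phenyl]prop-2-yn-1-one
Conditions: activated MnO2 (15 equiv), CH2Cl2, rt
Reagents that add atoms: none
Why: Neutral MnO2 oxidation of a benzylic/propargylic alcohol; it avoids acid, which would ionise this electron-rich carbinol or cleave the acetal, and does not touch the prenyl alkene.

**Step 9 (key step)**
Reactants: 16 ynone
Product: 17 2-[3,4-bis(TBSO)phenyl]-3-{[(3-methylbut-2-en-1-yl)oxy]methyl}-5,7-bis(TIPSO)-4H-chromen-4-one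
Conditions: IPrAuNTf2 (5 mol%), 2,6-di-tert-butyl-4-methylpyridine (10 mol%), 4 Å MS, dry DCE (0.05 M), 0 °C → rt
Reagents that add atoms: none (isomerisation)
Why: Proposed new method: a π-acid-catalysed 6-endo-dig carboalkoxylation of an o-(alkoxymethoxy)aryl ynone, in which the acetal aryl-oxygen adds anti to the Au-activated alkyne at the β-carbon (favoured by ynone polarisation and the electron-rich B ring) to give an O-alkoxymethyl oxonium/C3-vinyl-gold species that expels the prenyloxymethyl oxocarbenium as a contact ion pair, which the nucleophilic C3–Au bond then captures to form C3–CH2 and release LAu+ (net 1,3 O→C shift); the closest known reactions are the Pt(II)/Au(I)-catalysed carboalkoxylation of o-alkynylphenyl acetals to 3-(α-alkoxyalkyl)benzofurans (5-endo) and the electrophilic 6-endo iodocyclisation of o-alkoxyaryl ynones to 3-iodochromones, and the bulky, weakly basic 6-OTIPS oxygen has no low-energy migrating group, so it should not compete.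

**Step 10**
Reactants: 17 tetra-silyl flavone
Product: 18 ophioglonol prenyl ether (target)
Conditions: TBAF (5 equiv), AcOH (5 equiv), THF, 0 °C → rt; pH 6 buffer work-up under Ar
Reagents that add atoms: none
Why: Fluoride desilylation of the four aryl silyl ethers; the AcOH buffer prevents phenoxide-driven vinylogous loss of the C3–CH2–O-prenyl group and catechol oxidation, and the prenyl ether is inert to fluoride.

## Compound list

1 | prenol (3-methylbut-2-en-1-ol) | CC(C)=CCO | starting material
2 | dibromomethane | BrCBr | starting material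
3 | bis(prenyloxy)methane | CC(C)=CCOCOCC=C(C)C | intermediate
4 | acetyl chloride | CC(=O)Cl | starting material
5 | chloromethyl prenyl ether | CC(C)=CCOCCl | intermediate
6 | 2,4,6-trihydroxybenzaldehyde | O=Cc1c(O)cc(O)cc1O | starting material
7 | triisopropylsilyl chloride | CC(C)[Si](Cl)(C(C)C)C(C)C | starting material
8 | 2-hydroxy-4,6-bis(triisopropylsilyloxy)benzaldehyde | O=Cc1c(O)cc(O[Si](C(C)C)(C(C)C)C(C)C)cc1O[Si](C(C)C)(C(C)C)C(C)C | intermediate
9 | 2-[(prenyloxy)methoxy]-4,6-bis(triisopropylsilyloxy)benzaldehyde | O=Cc1c(OCOCC=C(C)C)cc(O[Si](C(C)C)(C(C)C)C(C)C)cc1O[Si](C(C)C)(C(C)C)C(C)C | intermediate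
10 | 3,4-dihydroxybenzaldehyde | O=Cc1ccc(O)c(O)c1 | starting material
11 | tert-butyldimethylsilyl chloride | CC(C)(C)[Si](C)(C)Cl | starting material
12 | 3,4-bis(tert-butyldimethylsilyloxy)benzaldehyde | O=Cc1ccc(O[Si](C)(C)C(C)(C)C)c(O[Si](C)(C)C(C)(C)C)c1 | intermediate
13 | carbon tetrabromide | BrC(Br)(Br)Br | starting material
14 | 4-(2,2-dibromovinyl)-1,2-bis(tert-butyldimethylsilyloxy)benzene | BrC(Br)=Cc1ccc(O[Si](C)(C)C(C)(C)C)c(O[Si](C)(C)C(C)(C)C)c1 | intermediate
15 | (±)-propargylic alcohol (A-ring carbinol, B-ring alkyne) | OC(C#Cc1ccc(O[Si](C)(C)C(C)(C)C)c(O[Si](C)(C)C(C)(C)C)c1)c1c(OCOCC=C(C)C)cc(O[Si](C(C)C)(C(C)C)C(C)C)cc1O[Si](C(C)C)(C(C)C)C(C)C | intermediate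
16 | aryl ynone | O=C(C#Cc1ccc(O[Si](C)(C)C(C)(C)C)c(O[Si](C)(C)C(C)(C)C)c1)c1c(OCOCC=C(C)C)cc(O[Si](C(C)C)(C(C)C)C(C)C)cc1O[Si](C(C)C)(C(C)C)C(C)C | intermediate
17 | 5,7-bis(TIPSO)-3',4'-bis(TBSO)-3-(prenyloxymethyl)flavone | CC(C)=CCOCc1c(-c2ccc(O[Si](C)(C)C(C)(C)C)c(O[Si](C)(C)C(C)(C)C)c2)oc2cc(O[Si](C(C)C)(C(C)C)C(C)C)cc(O[Si](C(C)C)(C(C)C)C(C)C)c2c1=O | intermediate
18 | ophioglonol prenyl ether | CC(C)=CCOCc1c(-c2ccc(O)c(O)c2)oc2cc(O)cc(O)c2c1=O | target

## Summary

**Total steps:** 10.

**Longest linear sequence:** 7 steps (steps 1 → 2 → 4 → 7 → 8 → 9 → 10, from prenol). The A-ring and B-ring branches are each 6 steps to the target.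

**Three steps most likely to fail:**

1. **Step 9 (proposed new carboalkoxylation).** Risks are protodeauration to the 3-H flavone, loss of the oxocarbenium, or interference from the prenyl alkene. Fallback with known chemistry: use MOMCl in step 4 (dropping steps 1–2), cyclise the MOM-ynone by electrophilic 6-endo iodocyclisation (ICl, CH2Cl2, −78 °C) to the 3-iodoflavone, then install the side chain by Stille coupling with tributyl[(prenyloxy)methyl]stannane (Pd(PPh3)4, CuI, DMF), followed by step 10.

2. **Steps 2/4 (generation and use of chloromethyl prenyl ether).** The reagent may ionise to prenyl chloride and formaldehyde, or alkylate the hydrogen-bonded phenol sluggishly. Fallback: build the acetal from the phenol side. Alkylate 8 with chloromethyl methyl sulfide (NaH, NaI, DMF) to the aryl MTM ether, then exchange with prenol using a thiophilic promoter (CuBr2/Bu4NBr, or MeOTf with a hindered pyridine) to give 9 without any α-chloro ether.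

3. **Step 7 (acetylide addition).** The aldehyde is hindered and electron-rich, O→O silyl migration is possible, and carbinol 15 is acid-labile. Fallback: avoid the alkoxide and the alcohol altogether. Pinnick-oxidise 9 to the benzoic acid, make the acid chloride under neutral conditions (Ghosez reagent), and run a Pd/Cu acyl-Sonogashira coupling with the terminal alkyne (from 14, n-BuLi then H2O quench) to reach ynone 16 directly.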